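The target is read as an α-ketol. In its cyclohexenone ring (C1 tertiary carbinol bearing C7H2OBz, C2 ketone, C3=C4, C5 carbinol, C6 benzoate carbon) the C1–OH/C2=O pair is the retron of an acyloin shift. Disconnecting C1–C6 by the reverse shift contracts the ring to a 1-(benzoyloxyacetyl)cyclopent-2-en-1-ol in which C6 is bonded to C2. In the forward sense one chelate-controlled 1,2-shift of C6 from C2 to C1 closes the six-membered ring and creates the C1 stereocentre. It also unveils the C2 ketone in conjugation with C3=C4 (the driving force) and carries C5 and C6 over unchanged. The cyclopentene precursor is built in four steps from (S)-4-silyloxycyclopentenone, whose C2–C6 bond is sacrificed.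

Key step: step 5

Remark: the target numbering C1–C7 is used for the same carbon atoms in every intermediate, and (S)-4-(tert-butyldimethylsilyloxy)cyclopent-2-en-1-one is taken as a catalogue compound.

Step 1
Reactants: 1 (S)-4-[(tert-butyldimethylsilyl)oxy]cyclopent-2-en-1-one
Product: 3 (4R,5S)-4-[(tert-butyldimethylsilyl)oxy]-5-hydroxycyclopent-2-en-1-one, via lithium dienolate 2 (not isolated)
Conditions: LiN(iPr)2 (1.1 equiv), THF, −78 °C; 2-(phenylsulfonyl)-3-phenyloxaziridine, −78 °C; AcOH quench
Reagents that add atoms: 2-(phenylsulfonyl)-3-phenyloxaziridine, O=S(=O)(N1OC1c1ccccc1)c1ccccc1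
Why: Electrophilic hydroxylation of a kinetic enolate with an N-sulfonyloxaziridine: α′-deprotonation at C6 gives the cross-conjugated dienolate 2, which keeps its silyloxy group at −78 °C because its loss would give an antiaromatic cyclopentadienone, and the oxidant approaches anti to the C5 silyloxy group, which sets C6 as (S), trans to C5.

Step 2
Reactants: 3 (4R,5S)-4-[(tert-butyldimethylsilyl)oxy]-5-hydroxycyclopent-2-en-1-one; 4 ethyl vinyl ether
Product: 6 (1S,4R,5S)-4-[(tert-butyldimethylsilyl)oxy]-1-(1-ethoxyethenyl)cyclopent-2-ene-1,5-diol, via 1-ethoxyvinyllithium 5 (not isolated)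
Conditions: 4, t-BuLi, THF, −78 to 0 °C (forms 5, 2.5 equiv); 3, THF, −78 °C; H2O quench
Reagents that add atoms: 1-ethoxyvinyllithium 5, [Li]C(=C)OCC, made from ethyl vinyl ether 4, C=COCC
Why: 1,2-Addition of an α-lithiated enol ether (acyl anion equivalent) to the enone carbonyl: the first equivalent of 5 turns the C6 hydroxyl into a lithium alkoxide that lies close to the carbonyl plane in a five-membered chelate and shields neither face, the C5 silyloxy group blocks its own face, and the second equivalent enters anti to it, which sets C2 as (S) with the new carbon C1 cis to the C6 oxygen.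

Step 3
Reactants: 6 (1S,4R,5S)-4-[(tert-butyldimethylsilyl)oxy]-1-(1-ethoxyethenyl)cyclopent-2-ene-1,5-diol
Product: 8 1-[(1S,4R,5S)-4-[(tert-butyldimethylsilyl)oxy]-1,5-dihydroxycyclopent-2-en-1-yl]-2-hydroxyethan-1-one, via ethyl hemiketal 7 (not isolated)
Conditions: OsO4 (2 mol %), N-methylmorpholine N-oxide (1.05 equiv), acetone–H2O, 0 °C
Reagents that add atoms: N-methylmorpholine N-oxide, C[N+]1([O-])CCOCC1 (its oxygen is passed on through OsO4, O=[Os](=O)(=O)=O); water, O
Why: OsO4-catalysed dihydroxylation of an enol ether: the electron-rich 1,1-disubstituted enol ether reacts far faster than the ring alkene flanked by two oxygenated carbons, and hemiketal 7 collapses with loss of ethanol, so C1 becomes the ketone and C7 gains its oxygen without touching a stereocentre.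

Step 4
Reactants: 8 1-[(1S,4R,5S)-4-[(tert-butyldimethylsilyl)oxy]-1,5-dihydroxycyclopent-2-en-1-yl]-2-hydroxyethan-1-one; 9 benzoyl chloride
Product: 10 2-[(1S,4R,5S)-5-(benzoyloxy)-4-[(tert-butyldimethylsilyl)oxy]-1-hydroxycyclopent-2-en-1-yl]-2-oxoethyl benzoate
Conditions: 9 (2.2 equiv), pyridine, DMAP (cat.), CH2Cl2, 0 °C
Reagents that add atoms: benzoyl chloride 9, O=C(Cl)c1ccccc1
Why: DMAP-catalysed O-acylation: the primary C7 and the secondary C6 hydroxyl are esterified, while the tertiary C2 hydroxyl next to the ketone is too hindered to react and stays free for the key step.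

Step 5
Reactants: 10 2-[(1S,4R,5S)-5-(benzoyloxy)-4-[(tert-butyldimethylsilyl)oxy]-1-hydroxycyclopent-2-en-1-yl]-2-oxoethyl benzoate
Product: 11 [(1R,5R,6S)-6-(benzoyloxy)-5-[(tert-butyldimethylsilyl)oxy]-1-hydroxy-2-oxocyclohex-3-en-1-yl]methyl benzoate
Conditions: Sc(OTf)3 (20 mol %), 4 Å MS, toluene, 60 °C
Reagents that add atoms: none
Why: α-Ketol (acyloin) rearrangement run as a ring enlargement, the reaction type known from 1-acylcyclopentanols and from the D-homoannulation of 17-hydroxy-20-oxo steroids: Sc(OTf)3 binds the C2 hydroxyl and the C1 ketone oxygen in a five-membered chelate, C6 shifts with its bonding pair from C2 to C1, and the C2 carbinol becomes the C2 ketone. The six-membered carbocycle is closed not by an exo or endo attack along a chain but by this suprafacial 1,2-shift through a three-centre transition state, in which C1–C6 forms as the C2–C6 bond of the cyclopentene breaks, so C6 migrates with retention and C5 is untouched. The new stereocentre C1 is controlled by the chelate and by C2: with both oxygens held syn, C6 can reach only the face of the C1 carbonyl that is turned towards it, and for the (S)-carbinol, whose acyl group is cis to the C6 benzoate, this leaves C7 cis and the C1 hydroxyl trans to that benzoate, which is (R). The step needs C6 and not the vinylic C3 to migrate; the shift is reversible, only the C6 shift gives a ketone conjugated with C3=C4 in an unstrained six-membered ring, and the unconjugated product of a C3 shift can return through the same chelate, so 11 is the thermodynamic sink. Neither C1 nor C2 carries a hydrogen and the medium is not basic, so no benzoate can be lost by β-elimination.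

Step 6
Reactants: 11 [(1R,5R,6S)-6-(benzoyloxy)-5-[(tert-butyldimethylsilyl)oxy]-1-hydroxy-2-oxocyclohex-3-en-1-yl]methyl benzoate
Product: 12 [(1R,5R,6S)-6-(benzoyloxy)-1,5-dihydroxy-2-oxocyclohex-3-en-1-yl]methyl benzoate (target)
Conditions: HF·pyridine, THF, 0 °C to rt
Reagents that add atoms: none
Why: Fluoride-induced cleavage of the silyl ether in a slightly acidic medium, chosen because basic fluoride could move the benzoyl group from O6 to the freed O5 or start a vinylogous elimination; no stereocentre is affected.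

Compound list
1 | (S)-4-[(tert-butyldimethylsilyl)oxy]cyclopent-2-en-1-one | O=C1C=C[C@@H](O[Si](C)(C)C(C)(C)C)C1 | starting material
2 | lithium (3R)-3-[(tert-butyldimethylsilyl)oxy]cyclopenta-1,4-dien-1-olate (cross-conjugated dienolate of 1, C2=C6) | [Li+].[O-]C1=C[C@H](O[Si](C)(C)C(C)(C)C)C=C1 | intermediate
3 | (4R,5S)-4-[(tert-butyldimethylsilyl)oxy]-5-hydroxycyclopent-2-en-1-one (trans) | O=C1C=C[C@@H](O[Si](C)(C)C(C)(C)C)[C@@H]1O | intermediate
4 | ethyl vinyl ether | C=COCC | starting material
5 | 1-ethoxyvinyllithium | [Li]C(=C)OCC | intermediate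
6 | (1S,4R,5S)-4-[(tert-butyldimethylsilyl)oxy]-1-(1-ethoxyethenyl)cyclopent-2-ene-1,5-diol | C=C(OCC)[C@]1(O)C=C[C@@H](O[Si](C)(C)C(C)(C)C)[C@@H]1O | intermediate
7 | ethyl hemiketal: (1S,4R,5S)-4-[(tert-butyldimethylsilyl)oxy]-1-(1-ethoxy-1,2-dihydroxyethyl)cyclopent-2-ene-1,5-diol, both epimers at the hemiketal carbon | OCC(O)(OCC)[C@]1(O)C=C[C@@H](O[Si](C)(C)C(C)(C)C)[C@@H]1O | intermediate
8 | 1-[(1S,4R,5S)-4-[(tert-butyldimethylsilyl)oxy]-1,5-dihydroxycyclopent-2-en-1-yl]-2-hydroxyethan-1-one | O=C(CO)[C@]1(O)C=C[C@@H](O[Si](C)(C)C(C)(C)C)[C@@H]1O | intermediate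
9 | benzoyl chloride | O=C(Cl)c1ccccc1 | starting material
10 | 2-[(1S,4R,5S)-5-(benzoyloxy)-4-[(tert-butyldimethylsilyl)oxy]-1-hydroxycyclopent-2-en-1-yl]-2-oxoethyl benzoate | O=C(COC(=O)c1ccccc1)[C@]1(O)C=C[C@@H](O[Si](C)(C)C(C)(C)C)[C@@H]1OC(=O)c1ccccc1 | intermediate
11 | [(1R,5R,6S)-6-(benzoyloxy)-5-[(tert-butyldimethylsilyl)oxy]-1-hydroxy-2-oxocyclohex-3-en-1-yl]methyl benzoate | O=C(OC[C@]1(O)C(=O)C=C[C@@H](O[Si](C)(C)C(C)(C)C)[C@@H]1OC(=O)c1ccccc1)c1ccccc1 | intermediate
12 | [(1R,5R,6S)-6-(benzoyloxy)-1,5-dihydroxy-2-oxocyclohex-3-en-1-yl]methyl benzoate | O=C(OC[C@]1(O)C(=O)C=C[C@@H](O)[C@@H]1OC(=O)c1ccccc1)c1ccccc1 | target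

Total step count: 6. Longest linear sequence: 6 steps (1 to 12).

Steps most likely to fail

1. Step 5 (ring enlargement).
- What may go wrong: the vinylic carbon C3 may migrate instead of C6 under kinetic control. Turnover may be slow because the migrating carbon carries an electron-withdrawing benzoate. Leakage through a non-chelated geometry may erode the C1 configuration.
- Fallback, from 8 back to 11: the primary hydroxyl alone is benzoylated (BzCl, one equivalent, 2,4,6-collidine, CH2Cl2, −20 °C) to the C7 monobenzoate F1. The C6 hydroxyl is then capped (Et3SiCl, imidazole, DMF) to give the C6 triethylsilyl ether F2. Its migrating carbon now bears a donor silyloxy group instead of an acyloxy group.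
- The shift is run on the aluminium alkoxide of the substrate (Al(OtBu)3, toluene, 80 °C), a classical chelating medium for ketol ring enlargement, and should give the ring-enlarged silyl ether F3. AcOH–THF–H2O removes only the triethylsilyl group to give the C6 alcohol F4, and BzCl, pyridine and DMAP lead to 11.

2. Step 2 (addition to the enone).
- What may go wrong: facial selectivity may be poor, because the C5 silyloxy group and the C6 alkoxide sit on opposite faces. Enolisation of the α-hydroxy enone by the basic reagent may also compete.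
- Fallback, from 3 back to 12: C2 is erased in step 5, so the other C2 epimer is used rather than discarded. The (1R)-adduct F5, formed by attack syn to the C5 silyloxy group, is separated and taken through the operations of steps 3 and 4. OsO4 and N-methylmorpholine N-oxide give, through the epimeric ethyl hemiketal F6, the (1R)-hydroxy ketone F7, and BzCl gives the (1R)-dibenzoate F8.
- Chelation would now lead to the wrong C1 epimer, so it is switched off. Me3SiOTf and 2,6-lutidine give the C2 trimethylsilyl ether F9. The bulky monodentate MeAl(OAr)2 (Ar = 2,6-di-tert-butyl-4-methylphenyl, CH2Cl2, −40 °C) then promotes the known shift of α-silyloxy ketones from the dipole-opposed conformer. In that conformer C6 reaches the other face of the C1 carbonyl, which should give the C1 trimethylsilyl ether F10 of the same (1R,5R,6S) series. HF·pyridine removes both silyl groups and gives 12.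

3. Step 1 (enolate hydroxylation).
- What may go wrong: the dienolate may lose silanolate, the enolate may attack the sulfonimine by-product, or proton exchange between product and enolate may limit conversion.
- Fallback, from 1 back to 3: oxidation with Mn(OAc)3 in refluxing benzene is the α′-acetoxylation of enones, which runs through a manganese enolate and needs no strong base. It should give the trans acetate F11. Lipase-catalysed methanolysis (Candida antarctica lipase B, MeOH, MTBE) then frees the alcohol 3.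

Further compounds
F1 | step 5 | 2-[(1S,4R,5S)-4-[(tert-butyldimethylsilyl)oxy]-1,5-dihydroxycyclopent-2-en-1-yl]-2-oxoethyl benzoate | O=C(COC(=O)c1ccccc1)[C@]1(O)C=C[C@@H](O[Si](C)(C)C(C)(C)C)[C@@H]1O
F2 | step 5 | 2-[(1S,4R,5S)-4-[(tert-butyldimethylsilyl)oxy]-1-hydroxy-5-[(triethylsilyl)oxy]cyclopent-2-en-1-yl]-2-oxoethyl benzoate | O=C(COC(=O)c1ccccc1)[C@]1(O)C=C[C@@H](O[Si](C)(C)C(C)(C)C)[C@@H]1O[Si](CC)(CC)CC
F3 | step 5 | [(1R,5R,6S)-5-[(tert-butyldimethylsilyl)oxy]-1-hydroxy-2-oxo-6-[(triethylsilyl)oxy]cyclohex-3-en-1-yl]methyl benzoate | O=C(OC[C@]1(O)C(=O)C=C[C@@H](O[Si](C)(C)C(C)(C)C)[C@@H]1O[Si](CC)(CC)CC)c1ccccc1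
F4 | step 5 | [(1R,5R,6S)-5-[(tert-butyldimethylsilyl)oxy]-1,6-dihydroxy-2-oxocyclohex-3-en-1-yl]methyl benzoate | O=C(OC[C@]1(O)C(=O)C=C[C@@H](O[Si](C)(C)C(C)(C)C)[C@@H]1O)c1ccccc1
F5 | step 2 | (1R,4R,5S)-4-[(tert-butyldimethylsilyl)oxy]-1-(1-ethoxyethenyl)cyclopent-2-ene-1,5-diol | C=C(OCC)[C@@]1(O)C=C[C@@H](O[Si](C)(C)C(C)(C)C)[C@@H]1O
F6 | step 2 | (1R,4R,5S)-4-[(tert-butyldimethylsilyl)oxy]-1-(1-ethoxy-1,2-dihydroxyethyl)cyclopent-2-ene-1,5-diol, both epimers at the hemiketal carbon | OCC(O)(OCC)[C@@]1(O)C=C[C@@H](O[Si](C)(C)C(C)(C)C)[C@@H]1O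
F7 | step 2 | 1-[(1R,4R,5S)-4-[(tert-butyldimethylsilyl)oxy]-1,5-dihydroxycyclopent-2-en-1-yl]-2-hydroxyethan-1-one | O=C(CO)[C@@]1(O)C=C[C@@H](O[Si](C)(C)C(C)(C)C)[C@@H]1O
F8 | step 2 | 2-[(1R,4R,5S)-5-(benzoyloxy)-4-[(tert-butyldimethylsilyl)oxy]-1-hydroxycyclopent-2-en-1-yl]-2-oxoethyl benzoate | O=C(COC(=O)c1ccccc1)[C@@]1(O)C=C[C@@H](O[Si](C)(C)C(C)(C)C)[C@@H]1OC(=O)c1ccccc1
F9 | step 2 | 2-[(1R,4R,5S)-5-(benzoyloxy)-4-[(tert-butyldimethylsilyl)oxy]-1-[(trimethylsilyl)oxy]cyclopent-2-en-1-yl]-2-oxoethyl benzoate | O=C(COC(=O)c1ccccc1)[C@@]1(O[Si](C)(C)C)C=C[C@@H](O[Si](C)(C)C(C)(C)C)[C@@H]1OC(=O)c1ccccc1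
F10 | step 2 | [(1R,5R,6S)-6-(benzoyloxy)-5-[(tert-butyldimethylsilyl)oxy]-2-oxo-1-[(trimethylsilyl)oxy]cyclohex-3-en-1-yl]methyl benzoate | O=C(OC[C@]1(O[Si](C)(C)C)C(=O)C=C[C@@H](O[Si](C)(C)C(C)(C)C)[C@@H]1OC(=O)c1ccccc1)c1ccccc1
F11 | step 1 | (4R,5S)-5-acetoxy-4-[(tert-butyldimethylsilyl)oxy]cyclopent-2-en-1-one | O=C1C=C[C@@H](O[Si](C)(C)C(C)(C)C)[C@@H]1OC(C)=O
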